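**Retrosynthetic overview**

1. Sophonorol F comes from its bis-MOM ether 28 by acetal removal. Ring C of 28 is cut at O1–C8a and C4–C4a, giving aryne 26 (ring A, from o-silylaryl triflate 11) and the four-atom unit O1–C2–C3–C4 carried by dioxolanone 24.
2. Enabling feature: ring C is joined to ring A only through the adjacent aromatic carbons C8a (ether O1) and C4a (ketone carbon C4), and C5, next to C4a, bears oxygen. A C4a≡C8a aryne polarized by the C5 oxygen takes the oxygen nucleophile at C8a and places the carbanion on C4a, within six-ring reach of C4.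
3. Dioxolanone 24 (a temporary ring) holds C3 in its final configuration, masks the tertiary C3 oxygen, activates C4 as an acyl acetal and carries O1 as a silyl ether. Fluoride unmasks both partners at once and the dioxolanone is destroyed in the same step.
4. C3 stereocentre: (R)-mandelate 18 by asymmetric transfer hydrogenation, then cis-dioxolanone 21, then hydroxymethylation trans to tert-butyl (self-regeneration of stereocentres).
5. Ring order: rings A and B are bought as benzenes and dressed by directed metalation (both prenyl groups); temporary dioxolanone ring in step 10; ring C last, in step 12.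

Key step: step 12

Remark on the chemistry (assumption): flavonoid numbering is used (O1, C2, C3, C4, C4a, C5 to C8, C8a; ring B primed). The facial sense of step 8 is assigned from the accepted model for this catalyst class; should it prove opposite, the enantiomeric ligand is used.

**Fragment 1: aryne precursor (steps 1 to 4)**

Step 1
Reactants: 1 5-methoxybenzene-1,3-diol
Product: 2 3-methoxy-5-(methoxymethoxy)phenol
Conditions: MOMCl (1.0 equiv), iPr2NEt, CH2Cl2, 0 °C
Reagents that add atoms: chloromethyl methyl ether, COCCl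
Why: Base-mediated O-alkylation (Williamson-type acetal ether formation) of a symmetric diphenol with one equivalent of MOMCl should give the mono-ether statistically, with diol and bis-ether separable and recyclable.

Step 2
Reactants: 2 3-methoxy-5-(methoxymethoxy)phenol
Product: 3 3-methoxy-5-(methoxymethoxy)phenyl N-isopropylcarbamate
Conditions: iPrNCO, Et3N (cat.), CH2Cl2, rt
Reagents that add atoms: isopropyl isocyanate, CC(C)N=C=O
Why: Amine-catalysed addition of the phenol to an isocyanate gives the N-monoalkyl carbamate, which serves as the strongest directing group and is removable under mild base.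

Step 3
Reactants: 3 3-methoxy-5-(methoxymethoxy)phenyl N-isopropylcarbamate
Product: 9 3-methoxy-5-(methoxymethoxy)-2-(3-methylbut-2-en-1-yl)-6-(trimethylsilyl)phenyl N-isopropylcarbamate, via N-silyl carbamate 4 (not isolated), via first aryllithium 5 (not isolated), via C,N-disilyl carbamate 6 (not isolated), via second aryllithium 7 (not isolated), via N-silyl prenyl carbamate 8 (not isolated)
Conditions: TMSOTf, TMEDA, Et2O, 0 °C to rt; n-BuLi (2.2 equiv), TMEDA, −78 °C; TMSCl (1.2 equiv), −78 to 0 °C; s-BuLi (1.3 equiv), −78 °C; CuBr·SMe2 (10 mol %), prenyl bromide, −78 to −20 °C; aq. NH4Cl/MeOH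
Reagents that add atoms: chlorotrimethylsilane, C[Si](C)(C)Cl; prenyl bromide (1-bromo-3-methylbut-2-ene), CC(C)=CCBr
Why: Two consecutive directed ortho-metalations of the in situ N-silylated O-aryl carbamate (Snieckus-type) are run in one pot with the N-silyl group kept on throughout: the first is expected at the carbon flanked by the carbamate and the OMOM group, the two strongest directing groups, and silyl quench gives the arylsilane that becomes C4a, while the second can only go to the remaining position next to the carbamate (between carbamate and OMe), where copper-catalysed SN2 allylation with prenyl bromide installs the C8 prenyl group before the N-silyl group is lost on work-up.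

Step 4
Reactants: 9 3-methoxy-5-(methoxymethoxy)-2-(3-methylbut-2-en-1-yl)-6-(trimethylsilyl)phenyl N-isopropylcarbamate
Product: 11 3-methoxy-5-(methoxymethoxy)-2-(3-methylbut-2-en-1-yl)-6-(trimethylsilyl)phenyl trifluoromethanesulfonate, via phenol 10 (not isolated)
Conditions: Et2NH, DBU, MeCN, 40 °C; then PhNTf2, rt
Reagents that add atoms: N-phenylbis(trifluoromethanesulfonimide), O=S(=O)(N(c1ccccc1)S(=O)(=O)C(F)(F)F)C(F)(F)F
Why: Base-induced E1cB cleavage of the N-monoalkyl carbamate (isocyanate trapped by Et2NH) and triflation of the phenoxide in the same pot give the Kobayashi-type o-silylaryl triflate without exposing the acid-labile arylsilane to acid.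

**Fragment 2: chiral four-atom unit (steps 5 to 11)**

Step 5
Reactants: 12 4-bromo-3-methoxyphenol
Product: 13 1-bromo-2-methoxy-4-(methoxymethoxy)benzene
Conditions: MOMCl, iPr2NEt, CH2Cl2, 0 °C to rt
Reagents that add atoms: chloromethyl methyl ether, COCCl
Why: Phenol O-alkylation with MOMCl (acetal protection) masks the future C4′ hydroxyl and creates, together with the methoxy group, a doubly activated site for metalation.

Step 6
Reactants: 13 1-bromo-2-methoxy-4-(methoxymethoxy)benzene
Product: 15 1-bromo-2-methoxy-4-(methoxymethoxy)-3-(3-methylbut-2-en-1-yl)benzene, via aryllithium 14 (not isolated)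
Conditions: LiTMP (lithium 2,2,6,6-tetramethylpiperidide), THF, −78 °C; CuBr·SMe2 (10 mol %), prenyl bromide, −78 to 0 °C
Reagents that add atoms: prenyl bromide (1-bromo-3-methylbut-2-ene), CC(C)=CCBr
Why: Directed ortho-metalation by a hindered lithium amide, which does not undergo bromine–lithium exchange, at the carbon between the OMe and OMOM oxygens, followed by copper-catalysed SN2 allylation, places the prenyl group at C3′.

Step 7
Reactants: 15 1-bromo-2-methoxy-4-(methoxymethoxy)-3-(3-methylbut-2-en-1-yl)benzene
Product: 17 ethyl 2-[2-methoxy-4-(methoxymethoxy)-3-(3-methylbut-2-en-1-yl)phenyl]-2-oxoacetate, via aryllithium 16 (not isolated)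
Conditions: n-BuLi, THF, −78 °C; then added to diethyl oxalate (3 equiv), THF, −78 °C
Reagents that add atoms: diethyl oxalate, CCOC(=O)C(=O)OCC
Why: Bromine–lithium exchange and acylation of the aryllithium by excess diethyl oxalate (inverse addition to avoid double addition) give the aryl α-keto ester.

Step 8
Reactants: 17 ethyl 2-[2-methoxy-4-(methoxymethoxy)-3-(3-methylbut-2-en-1-yl)phenyl]-2-oxoacetate
Product: 18 ethyl (2R)-2-hydroxy-2-[2-methoxy-4-(methoxymethoxy)-3-(3-methylbut-2-en-1-yl)phenyl]acetate
Conditions: RuCl[(S,S)-TsDPEN](p-cymene) (1 mol %), HCO2H/Et3N (5:2), DMF, 25 °C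
Reagents that add atoms: none
Why: Noyori–Ikariya asymmetric transfer hydrogenation of the aryl α-keto ester sets the mandelate stereocentre, the (S,S)-ligand delivering hydride to the face fixed by the aryl/η6-arene contact, which corresponds to (R), and leaves the trisubstituted alkene untouched.

Step 9
Reactants: 18 ethyl (2R)-2-hydroxy-2-[2-methoxy-4-(methoxymethoxy)-3-(3-methylbut-2-en-1-yl)phenyl]acetate
Product: 19 (2R)-2-hydroxy-2-[2-methoxy-4-(methoxymethoxy)-3-(3-methylbut-2-en-1-yl)phenyl]acetic acid
Conditions: LiOH, THF/H2O, 0 °C; then cold 1 M HCl to pH 3, rapid extraction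
Reagents that add atoms: lithium hydroxide, [Li+].[OH-]
Why: Mild saponification of the ester gives the α-hydroxy acid without epimerisation, since the intermediate carboxylate resists enolisation.

Step 10
Reactants: 19 (2R)-2-hydroxy-2-[2-methoxy-4-(methoxymethoxy)-3-(3-methylbut-2-en-1-yl)phenyl]acetic acid
Product: 21 (2R,5R)-2-tert-butyl-5-[2-methoxy-4-(methoxymethoxy)-3-(3-methylbut-2-en-1-yl)phenyl]-1,3-dioxolan-4-one, via bis-silyl hydroxy acid 20 (not isolated)
Conditions: TMSCl, Et3N, CH2Cl2, 0 °C to rt; then t-BuCHO, TMSOTf (5 mol %), −78 °C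
Reagents that add atoms: pivalaldehyde, CC(C)(C)C=O
Why: Silyl-triflate-catalysed acetalisation of the bis-silylated α-hydroxy acid with pivalaldehyde (Seebach dioxolanone formation under Noyori-type conditions) gives the cis-acetal under kinetic control, the mandelate centre placing tert-butyl and aryl on the same face, so the new acetal centre is (2R).

Step 11
Reactants: 21 (2R,5R)-2-tert-butyl-5-[2-methoxy-4-(methoxymethoxy)-3-(3-methylbut-2-en-1-yl)phenyl]-1,3-dioxolan-4-one
Product: 24 (2R,5S)-2-tert-butyl-5-[2-methoxy-4-(methoxymethoxy)-3-(3-methylbut-2-en-1-yl)phenyl]-5-[(trimethylsilyloxy)methyl]-1,3-dioxolan-4-one, via lithium enolate 22 (not isolated), via lithium aldolate 23 (not isolated)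
Conditions: LiN(SiMe3)2, THF, −78 °C; CH2O (monomeric gas, from cracked paraformaldehyde), −78 °C; TMSCl, −78 to −30 °C; cold aq. NaHCO3
Reagents that add atoms: formaldehyde, C=O; chlorotrimethylsilane, C[Si](C)(C)Cl
Why: Self-regeneration of stereocentres: the planar lithium enolate is attacked by formaldehyde on the face opposite to the tert-butyl group (aldol addition), which sets the quaternary centre as (5S), and the aldolate is trapped as its trimethylsilyl ether.

**Union and completion (steps 12 and 13)**

Step 12
Reactants: 11 3-methoxy-5-(methoxymethoxy)-2-(3-methylbut-2-en-1-yl)-6-(trimethylsilyl)phenyl trifluoromethanesulfonate; 24 (2R,5S)-2-tert-butyl-5-[2-methoxy-4-(methoxymethoxy)-3-(3-methylbut-2-en-1-yl)phenyl]-5-[(trimethylsilyloxy)methyl]-1,3-dioxolan-4-one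
Product: 28 (3S)-3-hydroxy-7-methoxy-3-[2-methoxy-4-(methoxymethoxy)-3-(3-methylbut-2-en-1-yl)phenyl]-5-(methoxymethoxy)-8-(3-methylbut-2-en-1-yl)-2,3-dihydro-4H-chromen-4-one, via caesium alkoxide 25 (not isolated), via aryne 26 (not isolated), via aryl anion 27 (not isolated)
Conditions: CsF (4 equiv), DME, 60 °C, 11 (1.4 equiv) and 24 added together over 4 h; then aq. NH4Cl
Reagents that add atoms: none
Why: Proposed new method: fluoride strips the silyl ether of 24 to the caesium alkoxide 25 and at the same time triggers 1,2-elimination of 11 to aryne 26; the alkoxide oxygen adds to the aryne carbon C8a, remote from the C5–OMOM group (inductive polarization of a 3-alkoxyaryne), so that the aryl carbanion 27 arises at C4a, ortho to the new ether and stabilized by the neighbouring OMOM. This carbanion attacks the dioxolanone carbonyl (C4) through a six-membered transition state (6-exo-trig acyl substitution), which closes ring C, and collapse of the tetrahedral intermediate expels the acetal oxygen, which sheds pivalaldehyde and leaves the C3 alkoxide (free C3–OH after work-up). The closest known reaction types are the aryne annulation of salicylate esters to xanthones (phenoxide addition to the aryne followed by intramolecular acylation of the aryl anion) and the fluoride-induced O–H insertion of aliphatic alcohols into arynes; new here is the aliphatic, silyl-masked alkoxide combined with an acyl acetal as acceptor. No new stereocentre is formed: C3 is carried in from 24 with no bond to it made or broken, and should 25 undergo retro-aldol/aldol equilibration the tert-butyl acetal centre returns the same configuration. The step needs site selectivity on the aryne (C8a versus C4a, secured by the C5 oxygen against the steric bias of the C8 prenyl group), acylation of 27 in preference to protonation (secured by the proton-free silyl-masked nucleophile, the aprotic ether solvent and the activated acyl acetal), and O-arylation by the primary and not the tertiary oxygen (secured by tying the tertiary oxygen into the dioxolanone).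

Step 13
Reactants: 28 (3S)-3-hydroxy-7-methoxy-3-[2-methoxy-4-(methoxymethoxy)-3-(3-methylbut-2-en-1-yl)phenyl]-5-(methoxymethoxy)-8-(3-methylbut-2-en-1-yl)-2,3-dihydro-4H-chromen-4-one
Product: 29 sophonorol F, (3S)-3,5-dihydroxy-3-[4-hydroxy-2-methoxy-3-(3-methylbut-2-en-1-yl)phenyl]-7-methoxy-8-(3-methylbut-2-en-1-yl)-2,3-dihydro-4H-chromen-4-one
Conditions: HCl (0.5 M in MeOH), 0 °C to rt
Reagents that add atoms: none
Why: Acid-catalysed methanolysis of the two aryl methoxymethyl acetals under dilute, cold conditions (acetal exchange) frees the C5 and C4′ phenols, while the tertiary α-ketol and the prenyl groups are expected to survive.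

**Compound list**

1 | 5-methoxybenzene-1,3-diol | COc1cc(O)cc(O)c1 | starting material
2 | 3-methoxy-5-(methoxymethoxy)phenol | COCOc1cc(O)cc(OC)c1 | intermediate
3 | 3-methoxy-5-(methoxymethoxy)phenyl N-isopropylcarbamate | COCOc1cc(OC)cc(OC(=O)NC(C)C)c1 | intermediate
4 | 3-methoxy-5-(methoxymethoxy)phenyl N-isopropyl-N-(trimethylsilyl)carbamate (not isolated) | COCOc1cc(OC)cc(OC(=O)N(C(C)C)[Si](C)(C)C)c1 | intermediate
5 | 2-lithio derivative of 4, lithium between carbamate and OMOM (not isolated) | COCOc1cc(OC)cc(OC(=O)N(C(C)C)[Si](C)(C)C)c1[Li] | intermediate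
6 | 5-methoxy-3-(methoxymethoxy)-2-(trimethylsilyl)phenyl N-isopropyl-N-(trimethylsilyl)carbamate (not isolated) | COCOc1cc(OC)cc(OC(=O)N(C(C)C)[Si](C)(C)C)c1[Si](C)(C)C | intermediate
7 | 6-lithio derivative of 6, lithium between carbamate and OMe (not isolated) | COCOc1cc(OC)c([Li])c(OC(=O)N(C(C)C)[Si](C)(C)C)c1[Si](C)(C)C | intermediate
8 | N-silylated form of 9 (not isolated) | COCOc1cc(OC)c(CC=C(C)C)c(OC(=O)N(C(C)C)[Si](C)(C)C)c1[Si](C)(C)C | intermediate
9 | 3-methoxy-5-(methoxymethoxy)-2-(3-methylbut-2-en-1-yl)-6-(trimethylsilyl)phenyl N-isopropylcarbamate | COCOc1cc(OC)c(CC=C(C)C)c(OC(=O)NC(C)C)c1[Si](C)(C)C | intermediate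
10 | 3-methoxy-5-(methoxymethoxy)-2-(3-methylbut-2-en-1-yl)-6-(trimethylsilyl)phenol (not isolated) | COCOc1cc(OC)c(CC=C(C)C)c(O)c1[Si](C)(C)C | intermediate
11 | 3-methoxy-5-(methoxymethoxy)-2-(3-methylbut-2-en-1-yl)-6-(trimethylsilyl)phenyl trifluoromethanesulfonate | COCOc1cc(OC)c(CC=C(C)C)c(OS(=O)(=O)C(F)(F)F)c1[Si](C)(C)C | intermediate
12 | 4-bromo-3-methoxyphenol | COc1cc(O)ccc1Br | starting material
13 | 1-bromo-2-methoxy-4-(methoxymethoxy)benzene | COCOc1ccc(Br)c(OC)c1 | intermediate
14 | 3-lithio derivative of 13, lithium between OMe and OMOM (not isolated) | COCOc1ccc(Br)c(OC)c1[Li] | intermediate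
15 | 1-bromo-2-methoxy-4-(methoxymethoxy)-3-(3-methylbut-2-en-1-yl)benzene | COCOc1ccc(Br)c(OC)c1CC=C(C)C | intermediate
16 | [2-methoxy-4-(methoxymethoxy)-3-(3-methylbut-2-en-1-yl)phenyl]lithium (not isolated) | COCOc1ccc([Li])c(OC)c1CC=C(C)C | intermediate
17 | ethyl 2-[2-methoxy-4-(methoxymethoxy)-3-(3-methylbut-2-en-1-yl)phenyl]-2-oxoacetate | CCOC(=O)C(=O)c1ccc(OCOC)c(CC=C(C)C)c1OC | intermediate
18 | ethyl (2R)-2-hydroxy-2-[2-methoxy-4-(methoxymethoxy)-3-(3-methylbut-2-en-1-yl)phenyl]acetate | CCOC(=O)[C@H](O)c1ccc(OCOC)c(CC=C(C)C)c1OC | intermediate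
19 | (2R)-2-hydroxy-2-[2-methoxy-4-(methoxymethoxy)-3-(3-methylbut-2-en-1-yl)phenyl]acetic acid | OC(=O)[C@H](O)c1ccc(OCOC)c(CC=C(C)C)c1OC | intermediate
20 | trimethylsilyl (2R)-2-aryl-2-(trimethylsilyloxy)acetate, aryl as in 19 (not isolated) | C[Si](C)(C)OC(=O)[C@H](O[Si](C)(C)C)c1ccc(OCOC)c(CC=C(C)C)c1OC | intermediate
21 | (2R,5R)-2-tert-butyl-5-[2-methoxy-4-(methoxymethoxy)-3-(3-methylbut-2-en-1-yl)phenyl]-1,3-dioxolan-4-one (tert-butyl and aryl cis) | CC(C)(C)[C@H]1OC(=O)[C@@H](c2ccc(OCOC)c(CC=C(C)C)c2OC)O1 | intermediate
22 | lithium enolate of 21, (2R) (not isolated) | CC(C)(C)[C@H]1OC([O-])=C(c2ccc(OCOC)c(CC=C(C)C)c2OC)O1.[Li+] | intermediate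
23 | lithium alkoxide of the (2R,5S)-5-(hydroxymethyl) dioxolanone (not isolated) | CC(C)(C)[C@H]1OC(=O)[C@@](C[O-])(c2ccc(OCOC)c(CC=C(C)C)c2OC)O1.[Li+] | intermediate
24 | (2R,5S)-2-tert-butyl-5-[2-methoxy-4-(methoxymethoxy)-3-(3-methylbut-2-en-1-yl)phenyl]-5-[(trimethylsilyloxy)methyl]-1,3-dioxolan-4-one (aryl cis to tert-butyl) | CC(C)(C)[C@H]1OC(=O)[C@@](CO[Si](C)(C)C)(c2ccc(OCOC)c(CC=C(C)C)c2OC)O1 | intermediate
25 | caesium alkoxide of the (2R,5S)-5-(hydroxymethyl) dioxolanone (not isolated) | CC(C)(C)[C@H]1OC(=O)[C@@](C[O-])(c2ccc(OCOC)c(CC=C(C)C)c2OC)O1.[Cs+] | intermediate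
26 | 4-methoxy-6-(methoxymethoxy)-3-(3-methylbut-2-en-1-yl)-1,2-didehydrobenzene (aryne, not isolated) | COCOC1=CC(OC)=C(CC=C(C)C)C#C1 | intermediate
27 | caesium aryl anion formed by addition of 25 to 26, ether at C8a and carbanion at C4a (not isolated) | CC(C)(C)[C@H]1OC(=O)[C@@](COc2c(CC=C(C)C)c(OC)cc(OCOC)[c-]2)(c2ccc(OCOC)c(CC=C(C)C)c2OC)O1.[Cs+] | intermediate
28 | (3S)-3-hydroxy-7-methoxy-3-[2-methoxy-4-(methoxymethoxy)-3-(3-methylbut-2-en-1-yl)phenyl]-5-(methoxymethoxy)-8-(3-methylbut-2-en-1-yl)-2,3-dihydro-4H-chromen-4-one | COc1cc(OCOC)c2c(c1CC=C(C)C)OC[C@@](O)(c1ccc(OCOC)c(CC=C(C)C)c1OC)C2=O | intermediate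
29 | sophonorol F, (3S)-3,5-dihydroxy-3-[4-hydroxy-2-methoxy-3-(3-methylbut-2-en-1-yl)phenyl]-7-methoxy-8-(3-methylbut-2-en-1-yl)-2,3-dihydro-4H-chromen-4-one | COc1cc(O)c2c(c1CC=C(C)C)OC[C@@](O)(c1ccc(O)c(CC=C(C)C)c1OC)C2=O | target

**Step count and risks**

Total step count: 13. Longest linear sequence: 9 steps (steps 5 to 11, then 12 and 13); fragment 1 contributes 4 steps (steps 1 to 4).

Steps most likely to fail:

1. Step 12 (bears the label). What may go wrong: protonation of the aryl anion before acyl transfer, so that the reaction stalls at O-arylation; fragmentation of the unmasked alkoxide by retro-aldol loss of formaldehyde or by intermolecular acyl transfer; erosion of site selectivity on the aryne by the flanking prenyl group. Fallback with known chemistry, setting out from bromide 15 and using triflate 11: bromine–lithium exchange of 15 (n-BuLi, THF, −78 °C), transmetalation with ZnCl2 and Negishi coupling with ethyl 2-bromoacrylate (Pd(PPh3)4) would give ethyl 2-[2-methoxy-4-(methoxymethoxy)-3-(3-methylbut-2-en-1-yl)phenyl]prop-2-enoate F1. Saponification (LiOH, THF/H2O) would give the corresponding 2-arylacrylic acid F2. Reaction of F2 with 11 and CsF in THF at 100 to 125 °C is the known insertion of an aryne into the C–O bond of an α,β-unsaturated carboxylic acid (carboxylate addition at C8a, 1,3-acyl shift to C4a, then 6-endo oxa-Michael closure) and should give the racemic isoflavanone F3. Enolisation of F3 (NaN(SiMe3)2, THF, −78 °C) and hydroxylation with the appropriate enantiomer of the Davis (camphorylsulfonyl)oxaziridine should install the C3 hydroxyl with reagent control. The fallback comes back to the route at 28.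

2. Step 3. What may go wrong: loss of site control in the first metalation (lithiation next to OMe instead of next to OMOM), an error that the second metalation in the same pot would inherit, or incomplete silyl quench before the second base is added. Fallback, setting out from diol 1 and making both metalation sites unambiguous by symmetry: double carbamoylation (iPrNCO, Et3N) would give 5-methoxy-1,3-phenylene bis(N-isopropylcarbamate) F4. Double N-silylation (TMSOTf, TMEDA), lithiation at the unique carbon between the two carbamates, TMSCl quench and aqueous work-up would give the 2-(trimethylsilyl) bis-carbamate F5. Renewed N-silylation, a second metalation at either of the two equivalent carbons next to OMe and copper-catalysed prenylation would give the 4-prenyl-2-silyl bis-carbamate F6. Cleavage of both carbamates (Et2NH, DBU, MeCN) would give 5-methoxy-4-(3-methylbut-2-en-1-yl)-2-(trimethylsilyl)benzene-1,3-diol F7. Mono-protection of the less hindered hydroxyl of F7 (NaH, 1 equiv, MOMCl, THF, −78 to 0 °C; the other hydroxyl is flanked by silyl and prenyl) comes back to the route at phenol 10, which is triflated as in step 4.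

3. Step 13. What may go wrong: acid-promoted dehydration of the tertiary α-ketol towards the isoflavone, or cyclisation of the freed C4′ phenol onto the neighbouring prenyl group during acetal cleavage. Fallback without Brønsted acid, setting out from 28: TMSOTf and 2,2′-bipyridyl in CH2Cl2 at 0 °C to rt convert aryl methoxymethyl ethers through bipyridinium intermediates into aryl silyl ethers and silylate the tertiary alcohol, which should give the tris(trimethylsilyl) ether F8. Brief methanolysis of F8 (KF cat., MeOH, 0 °C) removes the three silyl groups and comes back to the route at 29.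

Further compounds
F1 | step 12 | ethyl 2-[2-methoxy-4-(methoxymethoxy)-3-(3-methylbut-2-en-1-yl)phenyl]prop-2-enoate | CCOC(=O)C(=C)c1ccc(OCOC)c(CC=C(C)C)c1OC
F2 | step 12 | 2-[2-methoxy-4-(methoxymethoxy)-3-(3-methylbut-2-en-1-yl)phenyl]prop-2-enoic acid | OC(=O)C(=C)c1ccc(OCOC)c(CC=C(C)C)c1OC
F3 | step 12 | racemic 7-methoxy-3-[2-methoxy-4-(methoxymethoxy)-3-(3-methylbut-2-en-1-yl)phenyl]-5-(methoxymethoxy)-8-(3-methylbut-2-en-1-yl)-2,3-dihydro-4H-chromen-4-one | COc1cc(OCOC)c2c(c1CC=C(C)C)OCC(c1ccc(OCOC)c(CC=C(C)C)c1OC)C2=O
F4 | step 3 | 5-methoxy-1,3-phenylene bis(N-isopropylcarbamate) | COc1cc(OC(=O)NC(C)C)cc(OC(=O)NC(C)C)c1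
F5 | step 3 | 5-methoxy-2-(trimethylsilyl)-1,3-phenylene bis(N-isopropylcarbamate) | COc1cc(OC(=O)NC(C)C)c([Si](C)(C)C)c(OC(=O)NC(C)C)c1
F6 | step 3 | 5-methoxy-4-(3-methylbut-2-en-1-yl)-2-(trimethylsilyl)-1,3-phenylene bis(N-isopropylcarbamate) | COc1cc(OC(=O)NC(C)C)c([Si](C)(C)C)c(OC(=O)NC(C)C)c1CC=C(C)C
F7 | step 3 | 5-methoxy-4-(3-methylbut-2-en-1-yl)-2-(trimethylsilyl)benzene-1,3-diol | COc1cc(O)c([Si](C)(C)C)c(O)c1CC=C(C)C
F8 | step 13 | (3S)-7-methoxy-3-[2-methoxy-3-(3-methylbut-2-en-1-yl)-4-(trimethylsilyloxy)phenyl]-8-(3-methylbut-2-en-1-yl)-3,5-bis(trimethylsilyloxy)-2,3-dihydro-4H-chromen-4-one | COc1cc(O[Si](C)(C)C)c2c(c1CC=C(C)C)OC[C@@](O[Si](C)(C)C)(c1ccc(O[Si](C)(C)C)c(CC=C(C)C)c1OC)C2=O
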